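The data are calculated on assumed constants, noise included.

3 questions stand for the flask, and I answer them through the fraction of starting material left, not the fraction made.

- north: starting material 2 M; gas phase 130 mM (held); run made earlier
- flask: starting material 1.3 M; gas phase 130 mM (held); time 5.0 min

north run (percent of the starting material charged)

| time / s | target / % | starting material / % |
|---|---|---|
| 10.0 | 2.6 | 96.4 |
| 15.0 | 4.0 | 95.4 |
| 25.0 | 8.5 | 91.4 |
| 30.0 | 10.6 | 88.6 |

(scatter of a reading: 0.5 percentage points)

- the earlier runs were read with a standard deviation of 0.5 percentage points
- at the start none of the gas phase is in solution

- spring: doubling the transfer coefficient of the gas phase, all else as stated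
- dusk: doubling the saturation concentration of gas phase, all else as stated

- the target standing at 5.0 min, as a percentage of the starting material charged
- the change that raises the amount of target at 5.0 min, in percent of the starting material charged most ("none" if none brings more than 2 percentage points) (spring / dusk / none)
- amount of target at 5.0 min, in percent of the starting material charged, after spring

From the first to the last north reading, the logarithm of the fraction left falls at 0.253 min⁻¹. This is my fading constant, a pseudo-first-order constant that carries the scatter of the readings. Held over 5.0 min, it leaves 28.2% in the flask. I take that as my upper bound on what is left, since the flask's charge is smaller than the north charge and so draws less on the gas.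

For the lower bound I hold the same north drop as a constant rate, 7.80 mM s⁻¹. That rate uses up the flask's charge in 2.78 min, shorter than the time asked, so the bound is 0%.

The last north reading has target and starting material summing to 99.2%, but that balance stands at 30.0 s, with 11.4% consumed, and it says nothing of the flask at 5.0 min. My bracket is then 71.8% to 100% for the starting material consumed in the flask, not for target.

The forecast gives 84% of target, from 73% to 94%, a figure that lies inside my bracket for what is consumed. It names dusk as best and puts spring at 88%, noting that “The mass balance closes within noise”.

    target ⇌ isomer of the product (K = 26.0, k = 0.00470 s⁻¹)
    dissolved gas → decomposed reagent (k = 0.00160 s⁻¹)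
    starting material + dissolved gas → target (k = 0.0800 M⁻¹ s⁻¹)
    gas phase ⇌ dissolved gas, rate k4*(csat - [dissolved gas]) (kL = 0.120 s⁻¹)
    dissolved gas + target → over-reacted product (k = 0.00250 M⁻¹ s⁻¹)

The flask gives 39.2% of target. The best change is none: spring moves target by −1.4 percentage points to 37.8%, and dusk moves it by −6.4 points. At 5.00 min the flask holds 47.4% as isomer of the product, and its 11% of starting material lies under my upper bound. For the same flask read at 3.0 min, the fading constant bounds what is left at 46.8%, and that neighbour holds 31%, with 44.0% of target.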